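**Retrosynthetic overview**
1. The target is the acetate of a 12-hydroxy-11,14-quinone; acetylation, O-demethylation and oxidative demethylation lead back to trimethoxyarene 21, in which all four rings are in place.
2. Ring B is cut at C5–C6 together with the C6=C7 alkene: a C5 radical, made from a C5 xanthate, closes 6-endo onto a β-stannylvinyl group on C8 and expels the tin radical.
3. Enabling feature: C5 is the one-carbon bridge of the 3-oxabicyclo[3.3.1]nonane formed by ring A and the C19–O–C20 lactone ring, flanked by the quaternary bridgeheads C4 and C10. As a ketone it lets C4 be methylated and C10 be arylated and hydroxymethylated; as a radical it has no β-hydrogen and is more open on the lactone face.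
4. Ring order: ring C (bought arene) and ring A (bought cyclohexanone ester) are joined at C9–C10 by ketone α-arylation; the lactone ring closes by aldol addition and lactonisation; ring B closes last.
5. Stereocentres: C4 by chiral-enamine methylation, C10 by the lactone bridge, C5 in the key step.

Key step: step 12

Assumption: in the chiral-enamine methylation (step 5) the face attacked depends on the lithium ligand; the toluene/HMPA protocol is taken to give the S ester from the D-valine auxiliary, and if it gave the R ester the THF protocol or the L-valine auxiliary would be used.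

Positions in the polycyclic compounds are given in abietane numbering (C19 = lactone carbonyl on C4, C20 = OCH2 on C10).

**Step 1**
Reactants: 1 1,2,4-trimethoxybenzene
Product: 3 2-(2,3,6-trimethoxyphenyl)propan-2-ol, via 2,3,6-trimethoxyphenyllithium 2 (not isolated)
Conditions: n-BuLi, THF, 0 °C; acetone, −78 °C → rt; H2O
Reagents that add atoms: acetone CC(C)=O
Why: Directed ortho-lithiation should occur at the ring position flanked by two methoxy groups, and the aryllithium adds to acetone (1,2-addition).

**Step 2**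
Reactants: 3 2-(2,3,6-trimethoxyphenyl)propan-2-ol
Product: 4 1,2,4-trimethoxy-3-(propan-2-yl)benzene
Conditions: Et3SiH, CF3CO2H, CH2Cl2, 0 °C → rt
Reagents that add atoms: none
Why: Ionic hydrogenation, in which the tertiary benzylic cation stabilised by two ortho methoxy groups is trapped by hydride from the silane.

**Step 3**
Reactants: 4 1,2,4-trimethoxy-3-(propan-2-yl)benzene
Product: 6 1-bromo-2,3,5-trimethoxy-4-(propan-2-yl)benzene, via 2,3,5-trimethoxy-4-isopropylphenyllithium 5 (not isolated)
Conditions: n-BuLi, TMEDA, Et2O, 0 °C; BrCH2CH2Br, −78 °C → rt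
Reagents that add atoms: 1,2-dibromoethane BrCCBr
Why: Directed ortho-metalation should remove the hydrogen para to the isopropyl group, because it is ortho to an unhindered methoxy group and acidified by two meta methoxy groups, whereas the other hydrogen is para to a methoxy group and next to a methoxy group twisted by the isopropyl group; bromine transfer then gives the bromide.

**Step 4**
Reactants: 7 methyl 2-oxocyclohexane-1-carboxylate; 8 tert-butyl D-valinate
Product: 9 methyl 2-{[(2R)-1-tert-butoxy-3-methyl-1-oxobutan-2-yl]amino}cyclohex-1-ene-1-carboxylate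
Conditions: TsOH·H2O (cat.), PhH, reflux, Dean–Stark
Reagents that add atoms: none
Why: Acid-catalysed condensation of a β-keto ester with a primary amine gives the conjugated, hydrogen-bonded enamino ester that carries the auxiliary for step 5.

**Step 5**
Reactants: 9 methyl 2-{[(2R)-1-tert-butoxy-3-methyl-1-oxobutan-2-yl]amino}cyclohex-1-ene-1-carboxylate
Product: 12 methyl (1S)-1-methyl-2-oxocyclohexane-1-carboxylate, via N-lithiated enamine 10 (not isolated), via methylated imine 11 (not isolated)
Conditions: LiN(i-Pr)2, PhMe, −78 °C; HMPA, MeI, −78 → −40 °C; then 1 M HCl, rt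
Reagents that add atoms: iodomethane CI; water O
Why: Diastereoselective alkylation of the chelated lithium aza-enolate of a chiral enamine should set the quaternary C4 centre under control of the valine stereocentre, and hydrolysis releases the keto ester and the auxiliary.

**Step 6**
Reactants: 12 methyl (1S)-1-methyl-2-oxocyclohexane-1-carboxylate; 6 1-bromo-2,3,5-trimethoxy-4-(propan-2-yl)benzene
Product: 13 methyl (1S)-1-methyl-2-oxo-3-[2,3,5-trimethoxy-4-(propan-2-yl)phenyl]cyclohexane-1-carboxylate (C3 epimer mixture)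
Conditions: Pd(OAc)2 (3 mol %), XPhos (6 mol %), K3PO4, PhMe, 90 °C
Reagents that add atoms: none
Why: Palladium-catalysed α-arylation of a ketone enolate; only the CH2 side of the ketone can enolise, so the aryl group enters at the future C10, whose configuration is set again in step 7.

**Step 7**
Reactants: 13 methyl (1S)-1-methyl-2-oxo-3-[2,3,5-trimethoxy-4-(propan-2-yl)phenyl]cyclohexane-1-carboxylate
Product: 15 (1S,5R)-1-methyl-5-[2,3,5-trimethoxy-4-(propan-2-yl)phenyl]-3-oxabicyclo[3.3.1]nonane-2,9-dione, via cis-hydroxymethyl ketone 14 (not isolated)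
Conditions: (CH2O)n, DBU (0.3 equiv), THF, 45 °C
Reagents that add atoms: formaldehyde C=O
Why: Reversible base-catalysed aldol addition of the α-aryl ketone enolate to formaldehyde creates the quaternary C10, and because only the adduct with CH2OH cis to CO2Me can lactonise while the other reverts by retro-aldol, the mixture should funnel into the bridged lactone with C10 fixed by C4.

**Step 8**
Reactants: 15 (1S,5R)-1-methyl-5-[2,3,5-trimethoxy-4-(propan-2-yl)phenyl]-3-oxabicyclo[3.3.1]nonane-2,9-dione
Product: 16 (1S,5R)-5-[2-bromo-3,5,6-trimethoxy-4-(propan-2-yl)phenyl]-1-methyl-3-oxabicyclo[3.3.1]nonane-2,9-dione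
Conditions: NBS, MeCN, 0 °C → rt, dark
Reagents that add atoms: N-bromosuccinimide O=C1CCC(=O)N1Br
Why: Electrophilic aromatic bromination at the only free ring position (C8), which is para to the C12 and ortho to the C14 methoxy group; the ketone has no α-hydrogen.

**Step 9**
Reactants: 16 (1S,5R)-5-[2-bromo-3,5,6-trimethoxy-4-(propan-2-yl)phenyl]-1-methyl-3-oxabicyclo[3.3.1]nonane-2,9-dione
Product: 17 (1S,5R)-1-methyl-5-{3,5,6-trimethoxy-4-(propan-2-yl)-2-[(E)-2-(tributylstannyl)ethenyl]phenyl}-3-oxabicyclo[3.3.1]nonane-2,9-dione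
Conditions: (E)-Bu3SnCH=CHSnBu3 (3 equiv), Pd2(dba)3 (3 mol %), P(t-Bu)3 (12 mol %), CsF, dioxane, 100 °C
Reagents that add atoms: (E)-1,2-bis(tributylstannyl)ethene CCCC[Sn](CCCC)(CCCC)/C=C/[Sn](CCCC)(CCCC)CCCC
Why: Stille cross-coupling in which an excess of the distannane transfers one stannylvinyl group with retention of the E geometry, using a bulky electron-rich phosphine and fluoride activation for the doubly ortho-substituted bromide.

**Step 10**
Reactants: 17 (1S,5R)-1-methyl-5-{3,5,6-trimethoxy-4-(propan-2-yl)-2-[(E)-2-(tributylstannyl)ethenyl]phenyl}-3-oxabicyclo[3.3.1]nonane-2,9-dione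
Product: 18 (1S,5R,9S)-9-hydroxy-1-methyl-5-{3,5,6-trimethoxy-4-(propan-2-yl)-2-[(E)-2-(tributylstannyl)ethenyl]phenyl}-3-oxabicyclo[3.3.1]nonan-2-one (hydroxyl anti to the lactone bridge)
Conditions: NaBH4, MeOH–THF, 0 °C
Reagents that add atoms: none
Why: Borohydride reduction of the bridging ketone with hydride expected from the lactone face; the lactone is not reduced, and the carbinol configuration is lost again in step 12.

**Step 11**
Reactants: 18 (1S,5R,9S)-9-hydroxy-1-methyl-5-{3,5,6-trimethoxy-4-(propan-2-yl)-2-[(E)-2-(tributylstannyl)ethenyl]phenyl}-3-oxabicyclo[3.3.1]nonan-2-one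
Product: 20 O-[(1S,5R,9S)-1-methyl-2-oxo-5-{3,5,6-trimethoxy-4-(propan-2-yl)-2-[(E)-2-(tributylstannyl)ethenyl]phenyl}-3-oxabicyclo[3.3.1]nonan-9-yl] S-methyl carbonodithioate, via sodium xanthate 19 (not isolated)
Conditions: NaH, THF, 0 °C; CS2; MeI, 0 °C → rt
Reagents that add atoms: carbon disulfide S=C=S; iodomethane CI
Why: Xanthate formation (first stage of a Barton–McCombie deoxygenation), in which the small electrophile CS2 should reach the hindered alkoxide.

**Step 12**
Reactants: 20 O-[(1S,5R,9S)-1-methyl-2-oxo-5-{3,5,6-trimethoxy-4-(propan-2-yl)-2-[(E)-2-(tributylstannyl)ethenyl]phenyl}-3-oxabicyclo[3.3.1]nonan-9-yl] S-methyl carbonodithioate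
Product: 21 (4S,5R,10R)-11,12,14-trimethoxyabieta-6,8,11,13-tetraen-19,20-olide
Conditions: (Bu3Sn)2 (0.15 equiv), hν (sunlamp), PhH (0.01 M), reflux
Reagents that add atoms: none
Why: Bu3Sn• adds to the thiocarbonyl sulfur and the adduct fragments at C5–O to give the secondary C5 radical, which adds to the tin-bearing carbon C6 of the styrenyl unit on C8; the benzylic C7 radical then expels Bu3Sn• by β-scission, which forms the C6=C7 double bond and carries the chain. The closest known reaction types are Barton–McCombie radical generation from xanthates, radical allylation and vinylation by addition–fragmentation on allyl- and vinylstannanes (radicals add to β-stannylstyrenes at the tin-bearing carbon), and 6-endo cyclisation of alkyl radicals onto the terminal carbon of ortho-vinylarenes. Ring B closes in the 6-endo-trig mode because attack at C6 gives a benzylic β-stannyl radical, whereas 5-exo attack at C7 would give a non-benzylic α-stannyl radical that cannot pass on the chain. The new C5 stereocentre is controlled by the bicycle: the planar radical should be attacked on the lactone face (one syn-axial hydrogen at C20 and the sp2 C19) and not on the carbocyclic face (two syn-axial hydrogens at C1 and C3), so that C6 ends equatorial on ring A and H-5 anti to C20. The step needs cyclisation to outrun all other fates of the radical, which is secured by the absence of a stoichiometric hydrogen donor and by the quaternary C4 and C10, which leave no β-hydrogen for xanthate pyrolysis or alkene formation.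

**Step 13**
Reactants: 21 (4S,5R,10R)-11,12,14-trimethoxyabieta-6,8,11,13-tetraen-19,20-olide
Product: 22 (4S,5R,10R)-12-methoxy-11,14-dioxoabieta-6,8,12-trien-19,20-olide
Conditions: (NH4)2Ce(NO3)6 (2.5 equiv), MeCN–H2O, 0 °C
Reagents that add atoms: water O
Why: Oxidative demethylation of the para-dimethoxy pair at C11 and C14 by a one-electron oxidant, with water supplying the quinone oxygens, should leave the C12 methoxy group as a vinylogous ester.

**Step 14**
Reactants: 22 (4S,5R,10R)-12-methoxy-11,14-dioxoabieta-6,8,12-trien-19,20-olide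
Product: 24 (4S,5R,10R)-12-hydroxy-11,14-dioxoabieta-6,8,12-trien-19,20-olide, via 12-O-dichloroboryl quinone 23 (not isolated)
Conditions: BCl3, CH2Cl2, −78 → 0 °C; then H2O
Reagents that add atoms: none
Why: Chelation-assisted ether cleavage, in which BCl3 binds the C11 carbonyl and the neighbouring C12 methoxy oxygen and chloride removes the methyl group, should spare the hindered lactone and the alkene at low temperature.

**Step 15**
Reactants: 24 (4S,5R,10R)-12-hydroxy-11,14-dioxoabieta-6,8,12-trien-19,20-olide
Product: 25 CNP0596241.1, (4S,5R,10R)-12-acetoxy-11,14-dioxoabieta-6,8,12-trien-19,20-olide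
Conditions: Ac2O, pyridine, DMAP (cat.), CH2Cl2, 0 °C → rt
Reagents that add atoms: acetic anhydride CC(=O)OC(C)=O
Why: O-Acylation of the acidic 2-hydroxy-1,4-quinone under nucleophilic catalysis gives the enol acetate.

**Compound list**
1 | 1,2,4-trimethoxybenzene | COc1ccc(OC)c(OC)c1 | starting material
2 | 2,3,6-trimethoxyphenyllithium | [Li]c1c(OC)ccc(OC)c1OC | intermediate
3 | 2-(2,3,6-trimethoxyphenyl)propan-2-ol | COc1ccc(OC)c(C(C)(C)O)c1OC | intermediate
4 | 1,2,4-trimethoxy-3-(propan-2-yl)benzene | COc1ccc(OC)c(C(C)C)c1OC | intermediate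
5 | 2,3,5-trimethoxy-4-isopropylphenyllithium | [Li]c1cc(OC)c(C(C)C)c(OC)c1OC | intermediate
6 | 1-bromo-2,3,5-trimethoxy-4-(propan-2-yl)benzene | COc1c(Br)cc(OC)c(C(C)C)c1OC | intermediate
7 | methyl 2-oxocyclohexane-1-carboxylate | COC(=O)C1CCCCC1=O | starting material
8 | tert-butyl D-valinate | CC(C)[C@@H](N)C(=O)OC(C)(C)C | starting material
9 | methyl 2-{[(2R)-1-tert-butoxy-3-methyl-1-oxobutan-2-yl]amino}cyclohex-1-ene-1-carboxylate | COC(=O)C1=C(N[C@H](C(C)C)C(=O)OC(C)(C)C)CCCC1 | intermediate
10 | N-lithiated enamine of 9 | COC(=O)C1=C(N([Li])[C@H](C(C)C)C(=O)OC(C)(C)C)CCCC1 | intermediate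
11 | methylated imine (S at the new quaternary carbon) | CC(C)[C@@H](N=C1CCCC[C@]1(C)C(=O)OC)C(=O)OC(C)(C)C | intermediate
12 | methyl (1S)-1-methyl-2-oxocyclohexane-1-carboxylate | O=C1CCCC[C@]1(C)C(=O)OC | intermediate
13 | methyl (1S)-1-methyl-2-oxo-3-[2,3,5-trimethoxy-4-(propan-2-yl)phenyl]cyclohexane-1-carboxylate, C3 epimer mixture | COc1c(OC)c(C(C)C)c(OC)cc1C1CCC[C@](C)(C(=O)OC)C1=O | intermediate
14 | methyl (1S,3R)-3-(hydroxymethyl)-1-methyl-2-oxo-3-[2,3,5-trimethoxy-4-(propan-2-yl)phenyl]cyclohexane-1-carboxylate | COc1c(OC)c(C(C)C)c(OC)cc1[C@@]1(CO)CCC[C@](C)(C(=O)OC)C1=O | intermediate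
15 | (1S,5R)-1-methyl-5-[2,3,5-trimethoxy-4-(propan-2-yl)phenyl]-3-oxabicyclo[3.3.1]nonane-2,9-dione | COc1c(OC)c(C(C)C)c(OC)cc1[C@]12CCC[C@](C)(C(=O)OC1)C2=O | intermediate
16 | (1S,5R)-5-[2-bromo-3,5,6-trimethoxy-4-(propan-2-yl)phenyl]-1-methyl-3-oxabicyclo[3.3.1]nonane-2,9-dione | COc1c(OC)c(C(C)C)c(OC)c(Br)c1[C@]12CCC[C@](C)(C(=O)OC1)C2=O | intermediate
17 | (1S,5R)-1-methyl-5-{3,5,6-trimethoxy-4-(propan-2-yl)-2-[(E)-2-(tributylstannyl)ethenyl]phenyl}-3-oxabicyclo[3.3.1]nonane-2,9-dione | COc1c(OC)c(C(C)C)c(OC)c(/C=C/[Sn](CCCC)(CCCC)CCCC)c1[C@]12CCC[C@](C)(C(=O)OC1)C2=O | intermediate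
18 | (1S,5R,9S)-9-hydroxy analogue of 17 (hydroxyl anti to the lactone bridge) | COc1c(OC)c(C(C)C)c(OC)c(/C=C/[Sn](CCCC)(CCCC)CCCC)c1[C@]12CCC[C@](C)(C(=O)OC1)[C@H]2O | intermediate
19 | sodium xanthate of 18 | COc1c(OC)c(C(C)C)c(OC)c(/C=C/[Sn](CCCC)(CCCC)CCCC)c1[C@]12CCC[C@](C)(C(=O)OC1)[C@H]2OC(=S)[S-].[Na+] | intermediate
20 | S-methyl xanthate of 18 | COc1c(OC)c(C(C)C)c(OC)c(/C=C/[Sn](CCCC)(CCCC)CCCC)c1[C@]12CCC[C@](C)(C(=O)OC1)[C@H]2OC(=S)SC | intermediate
21 | (4S,5R,10R)-11,12,14-trimethoxyabieta-6,8,11,13-tetraen-19,20-olide | COc1c(OC)c(C(C)C)c(OC)c2c1[C@]13CCC[C@](C)(C(=O)OC1)[C@@H]3C=C2 | intermediate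
22 | (4S,5R,10R)-12-methoxy-11,14-dioxoabieta-6,8,12-trien-19,20-olide | COC1=C(C(C)C)C(=O)C2=C(C1=O)[C@]13CCC[C@](C)(C(=O)OC1)[C@@H]3C=C2 | intermediate
23 | 12-O-dichloroboryl derivative of 24 | ClB(Cl)OC1=C(C(C)C)C(=O)C2=C(C1=O)[C@]13CCC[C@](C)(C(=O)OC1)[C@@H]3C=C2 | intermediate
24 | (4S,5R,10R)-12-hydroxy-11,14-dioxoabieta-6,8,12-trien-19,20-olide | OC1=C(C(C)C)C(=O)C2=C(C1=O)[C@]13CCC[C@](C)(C(=O)OC1)[C@@H]3C=C2 | intermediate
25 | CNP0596241.1, (4S,5R,10R)-12-acetoxy-11,14-dioxoabieta-6,8,12-trien-19,20-olide | CC(=O)OC1=C(C(C)C)C(=O)C2=C(C1=O)[C@]13CCC[C@](C)(C(=O)OC1)[C@@H]3C=C2 | target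

**Totals**
Total step count: 15.
Longest linear sequence: 13 steps (steps 1–3, then 6–15); steps 4–5 are the second branch.

**Steps most likely to fail**

Step 12. The C5 radical may partition into 5-exo closure, undergo a 1,2-aryl shift from C10, be attacked on the carbocyclic face, or the tin chain may die at the hindered tin-bearing carbon. The fallback sets out from 16 and returns at 21, and separates ring closure from alkene formation. Suzuki–Miyaura coupling of 16 with potassium vinyltrifluoroborate (Pd(dppf)Cl2, Cs2CO3, THF–H2O, 80 °C) would give the C8-vinyl keto lactone F1. NaBH4 reduction would give the vinyl alcohol F2, and 1,1'-thiocarbonyldiimidazole (DMAP, PhMe, 90 °C) the imidazole-1-carbothioate F3. Slow addition of Bu3SnH/AIBN (PhH, reflux) would then run a hydride-terminated Barton–McCombie 6-endo cyclisation onto the unhindered CH2 terminus to give the 6,7-dihydro compound F4. Benzylic dehydrogenation with DDQ (dioxane, reflux) would give 21.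

Step 9. Oxidative addition and transmetalation may stall at a position flanked by a methoxy group and the bridgehead carbon, with double coupling and protodestannylation as side paths. The fallback sets out from 13 and returns at 17, and moves the coupling to a stage where C9 still carries a secondary carbon. NBS (MeCN, 0 °C) would give the bromo ketone F5, and the same Stille coupling would give the stannylvinyl ketone F6. Paraformaldehyde/DBU would then form the cis-hydroxymethyl ketone F7, which lactonises to 17.

Step 7. The epimer funnelling may be incomplete, and methoxide released on lactonisation may cleave the non-enolisable β-keto lactone by retro-Claisen attack. The fallback sets out from 13 and returns at 15, and replaces the reversible base-mediated aldol by a Lewis-acid aldol with separate acid lactonisation. Me3SiOTf/Et3N would give the silyl enol ether F8. A Sc(OTf)3-catalysed Mukaiyama aldol with aqueous formaldehyde would give 14 together with its C10 epimer. Camphorsulfonic acid (PhMe, 80 °C) would lactonise 14 to 15, and the epimer that cannot lactonise would be separated.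

**Further compounds**
F1 | step 12 | (1S,5R)-5-[2-ethenyl-3,5,6-trimethoxy-4-(propan-2-yl)phenyl]-1-methyl-3-oxabicyclo[3.3.1]nonane-2,9-dione | COc1c(OC)c(C(C)C)c(OC)c(C=C)c1[C@]12CCC[C@](C)(C(=O)OC1)C2=O
F2 | step 12 | 9-hydroxy analogue of F1 (hydroxyl anti to the lactone bridge) | COc1c(OC)c(C(C)C)c(OC)c(C=C)c1[C@]12CCC[C@](C)(C(=O)OC1)[C@H]2O
F3 | step 12 | O-alkyl imidazole-1-carbothioate of F2 | COc1c(OC)c(C(C)C)c(OC)c(C=C)c1[C@]12CCC[C@](C)(C(=O)OC1)[C@H]2OC(=S)n1ccnc1
F4 | step 12 | (4S,5R,10R)-11,12,14-trimethoxyabieta-8,11,13-trien-19,20-olide | COc1c(OC)c(C(C)C)c(OC)c2c1[C@]13CCC[C@](C)(C(=O)OC1)[C@@H]3CC2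
F5 | step 9 | methyl (1S)-3-[2-bromo-3,5,6-trimethoxy-4-(propan-2-yl)phenyl]-1-methyl-2-oxocyclohexane-1-carboxylate, C3 epimer mixture | COc1c(OC)c(C(C)C)c(OC)c(Br)c1C1CCC[C@](C)(C(=O)OC)C1=O
F6 | step 9 | methyl (1S)-1-methyl-2-oxo-3-{3,5,6-trimethoxy-4-(propan-2-yl)-2-[(E)-2-(tributylstannyl)ethenyl]phenyl}cyclohexane-1-carboxylate, C3 epimer mixture | COc1c(OC)c(C(C)C)c(OC)c(/C=C/[Sn](CCCC)(CCCC)CCCC)c1C1CCC[C@](C)(C(=O)OC)C1=O
F7 | step 9 | (1S,3R)-3-hydroxymethyl adduct of F6 | COc1c(OC)c(C(C)C)c(OC)c(/C=C/[Sn](CCCC)(CCCC)CCCC)c1[C@@]1(CO)CCC[C@](C)(C(=O)OC)C1=O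
F8 | step 7 | trimethylsilyl enol ether of 13 | COc1c(OC)c(C(C)C)c(OC)cc1C1=C(O[Si](C)(C)C)[C@@](C)(C(=O)OC)CCC1
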